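I was to read three flasks at 2.0 h, and what I wanted to know at that moment was how G had divided among its fates.

the same everywhere: Z 1.5 M; Q 1.35 M; D 1.58 M; time 2.0 h

|  | temperature |
|---|---|
| midnight | 20 °C |
| spring | 0 °C |
| dusk | −20 °C |

    Q + Q.G ⇌ Q.Q.G, settled at all times (K1 = 16 M⁻¹, ΔH1 = −26.0 kJ mol⁻¹)
    Z → G (k2 = 6.1 h⁻¹, Ea2 = 64.0 kJ mol⁻¹)
    D + G → D.G (k3 = 6.3 M⁻¹ h⁻¹, Ea3 = 53.0 kJ mol⁻¹)
    G → J (k4 = 0.82 h⁻¹, Ea4 = 75.0 kJ mol⁻¹)
    Q + G → Q.G (k5 = 3.9 M⁻¹ h⁻¹, Ea5 = 57.0 kJ mol⁻¹)
    (constants at −20 °C)

- for Q.G the Q.Q.G is counted in
- the list of constants is for −20 °C, to be carried to other temperatures by the activation energies and enthalpies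

- which flask leads in share of Q.G in all that became Q.G or D.G or J ("all alike" within 1.5 percentage points) (midnight / spring / dusk / all alike)
- share of Q.G in all that became Q.G or D.G or J, midnight
- share of Q.G in all that became Q.G or D.G or J, spring
- share of Q.G in all that became Q.G or D.G or J, dusk

I built a ladder of time scales, starting from the fastest rung, in dusk, where the listed constants apply directly. The balance of Q with Q.G is kept at every instant, and at the opening [Q] it stands at 21.6 Q.Q.G per unbound Q.G, so in dusk a captured G should cost about two Q. Next comes G, whose lifetime in dusk at the opening charges is 0.0623 h, and then Z, with a lifetime of 0.164 h, longer than that of G. In dusk these two lifetimes differ by a factor of 2.63 at the opening, so I did not treat G as steady, and I reckoned its split from the rates at which it is taken. The top rung is the run itself, 12.2 Z lifetimes long in dusk, so I took the reading to show a finished split rather than a moment in a race.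

That split is a comparison of rates at one moment. I named it the capture odds, a selectivity factor: the rate constant of capture by Q times [Q], divided by the rate constant of capture by D times [D] plus the rate constant of the step to J. At the opening charges of dusk it is 0.489, a share of 32.8%. For midnight I multiplied the constants by their factors, 40 for capture by Q, 31 for capture by D and 130 for J, which gave odds of 0.510 and a share of 33.8%. For spring I used the square roots of those factors as an approximation, which gave 0.516 and 34.0%. Spring and dusk, the ends of my list, differ by 1.2 percentage points, less than the margin, so I said the flasks were all alike. Since a capture in dusk costs about two Q, I expected the share there to lie somewhat lower.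

The forecast also said all alike, with 29.8% for midnight, 30.6% for spring and 30.5% for dusk, lower than my dusk share, on the ground that “these two effects nearly cancel”.

The simulation gave 29.9% in midnight, 30.7% in spring and 30.5% in dusk, so the answer was all alike. My dusk share stood 2.3 points above the simulated value, and the using up of Q is part of what holds dusk down: without that using up, dusk gives 39.9% instead of 30.5%. In a flask like dusk but charged with 0.95 M of D, the capture odds at the opening charges rise to 0.774, a share of 43.6% for that opening moment, and at the end that flask gave 39.1%.

The rate constants come from no measurement; the flask was simulated.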